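**Retrosynthetic overview**

- The 1,2-dioxan-3-ol is the closed tautomer of a γ-hydroperoxy ketone. It is unveiled last from its 3-ethoxy ketal, after hydrogen has replaced a temporary mercury substituent on C5.
- Key disconnections C3–C4 and O1–C6: one flask joins three components and closes the only ring. The components are an E-allylic boronic ester (boron on C4), 1-ethoxyvinyllithium (C3 and its methyl group) and H2O2 (O1–O2).
- Enabling feature: C4 lies between the hemiketal carbon C3 and the ring methylene C5. With C5=C6 drawn as an E-trisubstituted alkene, C4 becomes an allylic C–B stereocentre. Boron hands C4 to C3 with retention, and the C4 methyl group then steers, by allylic 1,3-strain, the 6-endo peroxymercuration that makes C6 the tertiary peroxide centre.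
- The allylic boronic ester comes from sparteine-mediated lithiation–borylation of an E-alkenyl boronate, made by zirconium-catalysed carboalumination of a terminal alkyne.
- The alkyne takes its methyl stereocentre from (S)-3-bromo-2-methylpropan-1-ol and its Z-styrene from a Lindlar reduction. Ring order: the 1,2-dioxane ring (step 9) is the only ring formed.

Key step: step 9

Remark: the ketal carbon C3 is carried as a mixture of epimers between steps 9 and 11 and converges in step 11; ethyl N,N-diisopropylcarbamate and (S)-3-bromo-2-methylpropan-1-ol are taken as purchasable.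

**Route**

Step 1
Reactants: 1 phenylacetylene; 2 1-bromo-5-chloropentane
Product: 4 (7-chlorohept-1-yn-1-yl)benzene, via lithium phenylacetylide 3 (not isolated)
Conditions: n-BuLi, THF, −78 °C; then 2, DMPU, −78 °C → rt
Reagents that add atoms: none
Why: SN2 alkylation of a lithium acetylide, chemoselective for the primary bromide over the chloride.

Step 2
Reactants: 4 (7-chlorohept-1-yn-1-yl)benzene; 5 (S)-3-bromo-2-methylpropan-1-ol
Product: 8 (R)-2-methyl-10-phenyldec-9-yn-1-ol, via Grignard reagent 6 (not isolated), via magnesium alkoxide 7 (not isolated)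
Conditions: 4, Mg, THF, reflux; 5, MeMgCl, THF, −20 °C; then both, Li2CuCl4 (cat.), THF, −20 → 0 °C; aq. NH4Cl
Reagents that add atoms: none
Why: Copper-catalysed Grignard cross-coupling (Kochi coupling) at the primary bromide joins the chains without touching the stereocentre taken from 5, which only changes its descriptor to R.

Step 3
Reactants: 8 (R)-2-methyl-10-phenyldec-9-yn-1-ol
Product: 9 (2R,9Z)-2-methyl-10-phenyldec-9-en-1-ol
Conditions: H2 (1 atm), Pd/CaCO3 poisoned with Pb(OAc)2, quinoline, EtOAc, rt
Reagents that add atoms: none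
Why: Lindlar semi-hydrogenation delivers both hydrogens syn to the aryl alkyne and so sets the Z-styrene.

Step 4
Reactants: 9 (2R,9Z)-2-methyl-10-phenyldec-9-en-1-ol
Product: 10 [(1Z,9R)-10-iodo-9-methyldec-1-en-1-yl]benzene
Conditions: I2, PPh3, imidazole, CH2Cl2, 0 °C → rt
Reagents that add atoms: iodine II
Why: Appel reaction; substitution takes place at the primary carbon only, so the neighbouring stereocentre is unaffected.

Step 5
Reactants: 10 [(1Z,9R)-10-iodo-9-methyldec-1-en-1-yl]benzene
Product: 11 [(1Z,9R)-9-methyldodec-1-en-11-yn-1-yl]benzene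
Conditions: LiC≡CH·H2NCH2CH2NH2, DMSO, 10 °C → rt
Reagents that add atoms: lithium acetylide–ethylenediamine complex [Li]C#C.NCCN
Why: SN2 alkynylation of the primary iodide by lithium acetylide in a dipolar aprotic solvent.

Step 6
Reactants: 11 [(1Z,9R)-9-methyldodec-1-en-11-yn-1-yl]benzene
Product: 13 [(1Z,9R,11E)-12-iodo-9,11-dimethyldodeca-1,11-dien-1-yl]benzene, via alkenylalane 12 (not isolated)
Conditions: AlMe3, Cp2ZrCl2 (cat.), CH2Cl2, 0 °C → rt; then I2, THF, −30 °C
Reagents that add atoms: trimethylaluminium C[Al](C)C; iodine II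
Why: Negishi zirconium-catalysed carboalumination adds methyl and aluminium syn across the terminal alkyne with methyl on the internal carbon, and iodinolysis with retention gives the E-alkenyl iodide that later decides which C6 substituent is cis to C4.

Step 7
Reactants: 13 [(1Z,9R,11E)-12-iodo-9,11-dimethyldodeca-1,11-dien-1-yl]benzene
Product: 15 2-[(1E,4R,11Z)-2,4-dimethyl-12-phenyldodeca-1,11-dien-1-yl]-4,4,5,5-tetramethyl-1,3,2-dioxaborolane, via alkenyllithium 14 (not isolated)
Conditions: t-BuLi (2 equiv), Et2O, −78 °C; then i-PrOBpin, −78 °C → rt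
Reagents that add atoms: 2-isopropoxy-4,4,5,5-tetramethyl-1,3,2-dioxaborolane CC(C)OB1OC(C)(C)C(C)(C)O1
Why: Lithium–iodine exchange and borylation of the alkenyllithium both proceed with retention of alkene geometry.

Step 8
Reactants: 15 2-[(1E,4R,11Z)-2,4-dimethyl-12-phenyldodeca-1,11-dien-1-yl]-4,4,5,5-tetramethyl-1,3,2-dioxaborolane; 16 ethyl N,N-diisopropylcarbamate
Product: 19 2-[(2R,3E,6R,13Z)-4,6-dimethyl-14-phenyltetradeca-3,13-dien-2-yl]-4,4,5,5-tetramethyl-1,3,2-dioxaborolane, via lithiated carbamate 17 (not isolated), via boronate complex 18 (not isolated)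
Conditions: 16, s-BuLi, (−)-sparteine, Et2O, −78 °C; then 15, −78 °C; MgBr2·OEt2, −78 °C → reflux
Reagents that add atoms: none
Why: Sparteine-mediated asymmetric lithiation–borylation: the (S)-configured lithiated carbamate adds to boron with retention and the alkenyl group then migrates with inversion (1,2-metallate rearrangement), which sets the boron-bearing carbon (the future C4) as R under reagent control and keeps the E-alkene.

Step 9
Reactants: 19 2-[(2R,3E,6R,13Z)-4,6-dimethyl-14-phenyltetradeca-3,13-dien-2-yl]-4,4,5,5-tetramethyl-1,3,2-dioxaborolane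
Product: 25 bromo[(4S,5R,6S)-3-ethoxy-3,4,6-trimethyl-6-[(2R,9Z)-2-methyl-10-phenyldec-9-en-1-yl]-1,2-dioxan-5-yl]mercury (C3 epimers), via lithium borate complex 20 (not isolated), via ethoxy boronic ester 21 (not isolated), via borate ketal 22 (not isolated), via hydroperoxy ketal 23 (not isolated), via organomercury acetate 24 (not isolated)
Conditions: CH2=C(OEt)Li (from CH2=CHOEt, t-BuLi, THF, −78 → 0 °C), then 19, THF, −78 °C; H2O2 (anhydrous, Et2O, 2.2 equiv), −78 → 0 °C; AcOH (1.1 equiv); Hg(OAc)2 (1.05 equiv), CH2Cl2, 0 °C; aq. KBr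
Reagents that add atoms: 1-ethoxyvinyllithium [Li]C(=C)OCC; hydrogen peroxide OO; mercury diacetate CC(=O)O[Hg]OC(C)=O; potassium bromide [K+].[Br-]
Why: Proposed new method: the borate complex from 19 and 1-ethoxyvinyllithium should be protonated by H2O2 at its terminal vinyl carbon, and the boron-bound oxocarbenium ion then triggers a 1,2-metallate shift of the allylic carbon C4 from boron to C3 with retention, which makes the C3–C4 bond; the LiOOH set free oxidises the new C3–B bond, and a second H2O2 under AcOH replaces the borate oxygen (the better leaving group next to the ethoxy-stabilised cation) by OOH to give the hydroperoxy ketal 23. Hg(OAc)2 then closes the 1,2-dioxane ring by 6-endo-trig anti peroxymercuration of the E-trisubstituted C5=C6 alkene, with Markovnikov attack of the terminal peroxide oxygen on the tertiary carbon C6 making the O1–C6 bond. The closest known reaction types are the protonation-induced migration of 1-alkoxyvinyl borates and the Zweifel olefination (1,2-metallate shift), oxidative work-up of boronic esters, perhydrolysis of ketals and enol ethers, and cycloperoxymercuration of unsaturated hydroperoxides. C4 keeps its configuration because the shift is suprafacial with retention; C6 is set by a chair-like transition state in which allylic 1,3-strain with the C6 methyl group (cis to C4 in the E-alkene) puts C4–H in the alkene plane and the C4 methyl group equatorial, so the tethered oxygen adds to the face that the E geometry translates into 6S with mercury anti and equatorial on C5, while the ketal carbon C3 forms as an inconsequential mixture. The step needs protonation at the enol-ether carbon rather than at the γ-carbon of the allyl borate (secured by the much higher nucleophilicity of the alkoxy-substituted vinyl borate), 6-endo rather than 5-exo closure (secured by the tertiary Markovnikov terminus), and reaction of the mercury salt at the alkene that carries the internal hydroperoxide rather than at the Z-styrene (secured by intramolecular delivery, one equivalent of Hg(OAc)2 and almost no excess H2O2).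

Step 10
Reactants: 25 bromo[(4S,5R,6S)-3-ethoxy-3,4,6-trimethyl-6-[(2R,9Z)-2-methyl-10-phenyldec-9-en-1-yl]-1,2-dioxan-5-yl]mercury (C3 epimers)
Product: 26 (4R,6S)-3-ethoxy-3,4,6-trimethyl-6-[(2R,9Z)-2-methyl-10-phenyldec-9-en-1-yl]-1,2-dioxane (C3 epimers)
Conditions: NaBH4, aq. NaOH, CH2Cl2, 0 °C
Reagents that add atoms: none
Why: Alkaline borohydride demercuration (radical chain through the alkylmercury hydride) replaces the temporary mercury by hydrogen at C5, which is not a stereocentre in the product, and should leave the O–O bond and the ketal intact.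

Step 11
Reactants: 26 (4R,6S)-3-ethoxy-3,4,6-trimethyl-6-[(2R,9Z)-2-methyl-10-phenyldec-9-en-1-yl]-1,2-dioxane (C3 epimers)
Product: 27 (3S,4R,6S)-3,4,6-trimethyl-6-[(2R,9Z)-2-methyl-10-phenyldec-9-en-1-yl]-1,2-dioxan-3-ol
Conditions: PPTS (cat.), THF–H2O, 0 °C → rt
Reagents that add atoms: water O
Why: Acid-catalysed hydrolysis of the cyclic peroxy ketal through its oxocarbenium ion; the hemiketal carbon equilibrates by ring–chain tautomerism to the anomerically favoured axial hydroxyl (3S), and C4 should not enolise under these mild conditions.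

**Compound list**

1 | phenylacetylene | C#Cc1ccccc1 | starting material
2 | 1-bromo-5-chloropentane | ClCCCCCBr | starting material
3 | lithium phenylacetylide | [Li]C#Cc1ccccc1 | intermediate
4 | (7-chlorohept-1-yn-1-yl)benzene | ClCCCCCC#Cc1ccccc1 | intermediate
5 | (S)-3-bromo-2-methylpropan-1-ol | OC[C@H](C)CBr | starting material
6 | (7-phenylhept-6-yn-1-yl)magnesium chloride | Cl[Mg]CCCCCC#Cc1ccccc1 | intermediate
7 | chloromagnesium (2S)-3-bromo-2-methylpropan-1-olate | Cl[Mg]OC[C@H](C)CBr | intermediate
8 | (R)-2-methyl-10-phenyldec-9-yn-1-ol | OC[C@H](C)CCCCCCC#Cc1ccccc1 | intermediate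
9 | (2R,9Z)-2-methyl-10-phenyldec-9-en-1-ol | OC[C@H](C)CCCCCC/C=C\c1ccccc1 | intermediate
10 | [(1Z,9R)-10-iodo-9-methyldec-1-en-1-yl]benzene | IC[C@H](C)CCCCCC/C=C\c1ccccc1 | intermediate
11 | [(1Z,9R)-9-methyldodec-1-en-11-yn-1-yl]benzene | C#CC[C@H](C)CCCCCC/C=C\c1ccccc1 | intermediate
12 | [(1E,4R,11Z)-2,4-dimethyl-12-phenyldodeca-1,11-dien-1-yl]dimethylalumane | C[Al](C)/C=C(\C)C[C@H](C)CCCCCC/C=C\c1ccccc1 | intermediate
13 | [(1Z,9R,11E)-12-iodo-9,11-dimethyldodeca-1,11-dien-1-yl]benzene | I/C=C(\C)C[C@H](C)CCCCCC/C=C\c1ccccc1 | intermediate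
14 | [(1E,4R,11Z)-2,4-dimethyl-12-phenyldodeca-1,11-dien-1-yl]lithium | [Li]/C=C(\C)C[C@H](C)CCCCCC/C=C\c1ccccc1 | intermediate
15 | 2-[(1E,4R,11Z)-2,4-dimethyl-12-phenyldodeca-1,11-dien-1-yl]-4,4,5,5-tetramethyl-1,3,2-dioxaborolane | CC1(C)OB(/C=C(\C)C[C@H](C)CCCCCC/C=C\c2ccccc2)OC1(C)C | intermediate
16 | ethyl N,N-diisopropylcarbamate | CCOC(=O)N(C(C)C)C(C)C | starting material
17 | (S)-1-lithioethyl N,N-diisopropylcarbamate (sparteine complex) | C[C@H]([Li])OC(=O)N(C(C)C)C(C)C | intermediate
18 | lithium {(1S)-1-[(diisopropylcarbamoyl)oxy]ethyl}[(1E,4R,11Z)-2,4-dimethyl-12-phenyldodeca-1,11-dien-1-yl](pinacolato)borate | [Li+].C[C@@H](OC(=O)N(C(C)C)C(C)C)[B-]1(OC(C)(C)C(C)(C)O1)/C=C(\C)C[C@H](C)CCCCCC/C=C\c2ccccc2 | intermediate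
19 | 2-[(2R,3E,6R,13Z)-4,6-dimethyl-14-phenyltetradeca-3,13-dien-2-yl]-4,4,5,5-tetramethyl-1,3,2-dioxaborolane | C[C@@H](B1OC(C)(C)C(C)(C)O1)/C=C(\C)C[C@H](C)CCCCCC/C=C\c2ccccc2 | intermediate
20 | lithium (1-ethoxyvinyl)[(2R,3E,6R,13Z)-4,6-dimethyl-14-phenyltetradeca-3,13-dien-2-yl](pinacolato)borate | [Li+].CCOC(=C)[B-]1(OC(C)(C)C(C)(C)O1)[C@H](C)/C=C(\C)C[C@H](C)CCCCCC/C=C\c2ccccc2 | intermediate
21 | 2-[(3R,4E,7R,14Z)-2-ethoxy-3,5,7-trimethyl-15-phenylpentadeca-4,14-dien-2-yl]-4,4,5,5-tetramethyl-1,3,2-dioxaborolane (C2 epimers) | CCOC(C)(B1OC(C)(C)C(C)(C)O1)[C@H](C)/C=C(\C)C[C@H](C)CCCCCC/C=C\c2ccccc2 | intermediate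
22 | 2-{[(3R,4E,7R,14Z)-2-ethoxy-3,5,7-trimethyl-15-phenylpentadeca-4,14-dien-2-yl]oxy}-4,4,5,5-tetramethyl-1,3,2-dioxaborolane (C2 epimers) | CCOC(C)(OB1OC(C)(C)C(C)(C)O1)[C@H](C)/C=C(\C)C[C@H](C)CCCCCC/C=C\c2ccccc2 | intermediate
23 | (3R,4E,7R,14Z)-2-ethoxy-2-hydroperoxy-3,5,7-trimethyl-15-phenylpentadeca-4,14-diene (C2 epimers) | CCOC(C)(OO)[C@H](C)/C=C(\C)C[C@H](C)CCCCCC/C=C\c1ccccc1 | intermediate
24 | (acetato)[(4S,5R,6S)-3-ethoxy-3,4,6-trimethyl-6-[(2R,9Z)-2-methyl-10-phenyldec-9-en-1-yl]-1,2-dioxan-5-yl]mercury (C3 epimers) | C[C@H](CCCCCC/C=C\c1ccccc1)C[C@@]1(C)[C@H]([Hg]OC(C)=O)[C@@H](C)C(C)(OCC)OO1 | intermediate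
25 | bromo[(4S,5R,6S)-3-ethoxy-3,4,6-trimethyl-6-[(2R,9Z)-2-methyl-10-phenyldec-9-en-1-yl]-1,2-dioxan-5-yl]mercury (C3 epimers) | C[C@H](CCCCCC/C=C\c1ccccc1)C[C@@]1(C)[C@H]([Hg]Br)[C@@H](C)C(C)(OCC)OO1 | intermediate
26 | (4R,6S)-3-ethoxy-3,4,6-trimethyl-6-[(2R,9Z)-2-methyl-10-phenyldec-9-en-1-yl]-1,2-dioxane (C3 epimers) | C[C@H](CCCCCC/C=C\c1ccccc1)C[C@@]1(C)C[C@@H](C)C(C)(OCC)OO1 | intermediate
27 | (3S,4R,6S)-3,4,6-trimethyl-6-[(2R,9Z)-2-methyl-10-phenyldec-9-en-1-yl]-1,2-dioxan-3-ol | C[C@H](CCCCCC/C=C\c1ccccc1)C[C@@]1(C)C[C@@H](C)[C@@](C)(O)OO1 | target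

**Step count and risks**

Total step count: 11. Longest linear sequence: 11 steps (from 1 and 2; 5 and 16 enter as purchased materials).

Steps most likely to fail:

(1) Step 9. The one-flask merger may fail in three ways: protonation of the allyl borate at its γ-carbon (protodeboronation with allylic transposition) instead of at the enol-ether carbon; loss of the ethoxy group during the oxidative stage, which would free an epimerisable ketone; or intermolecular peroxymercuration of the styrene by residual H2O2. The fallback uses known chemistry and sets out from 19. The borate complex 20 is formed as before and treated with I2 and then NaOMe (Zweifel olefination). This passes through the β-iodo boronic ester F1 and should give, after anti elimination, the isolable 2-ethoxy-1,4-diene F2 with retention at the migrating carbon. Anhydrous H2O2 with PPTS then adds to the enol ether in the Markovnikov sense to give the hydroperoxy ketal 23, where the route is rejoined. Isolated 23, free of excess H2O2, is closed with Hg(OAc)2 and KBr as in the last stage of step 9 to give 25.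

(2) Step 10. The β-peroxyalkyl radical formed during demercuration may fragment to an epoxide with loss of the O–O bond before it is reduced. The fallback sets out from 23, isolated as in the fallback above. Camphorsulfonic acid in CH2Cl2 should protonate the trisubstituted alkene, and the tertiary cation is captured by the hydroperoxide (cationic 6-endo Markovnikov cyclisation). Hydrogen rather than mercury then sits on C5 and no reduction is needed. The route is rejoined at 26, but without the anti-addition control of C6, so the C6 epimer would have to be removed by chromatography. No new compound is made (F0).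

(3) Step 11. Ketal hydrolysis may epimerise C4 by deprotonation of the oxocarbenium ion or of the ring-opened ketone, or the acid may rearrange the peroxide. The fallback sets out from 19 and runs the ring closure at the hemiketal level. Matteson homologation with (1,1-dichloroethyl)lithium (CH3CHCl2, LDA, THF, −100 °C, then ZnCl2) should give the α-chloro boronic ester F3 with retention at the migrating carbon. NaBO3 oxidation gives the methyl ketone F4. Anhydrous H2O2 converts it into the hydroperoxy hemiketal F5, which Hg(OAc)2 and KBr cyclise to the hemiketal organomercury bromide F6. n-Bu3SnH then removes mercury without reducing the masked ketone, and the route is rejoined at 27.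

**Further compounds**

F1 | step 9 | 2-[(3R,4E,7R,14Z)-2-ethoxy-1-iodo-3,5,7-trimethyl-15-phenylpentadeca-4,14-dien-2-yl]-4,4,5,5-tetramethyl-1,3,2-dioxaborolane (C2 epimers) | CCOC(CI)(B1OC(C)(C)C(C)(C)O1)[C@H](C)/C=C(\C)C[C@H](C)CCCCCC/C=C\c2ccccc2
F2 | step 9 | (3R,4E,7R,14Z)-2-ethoxy-3,5,7-trimethyl-15-phenylpentadeca-1,4,14-triene | CCOC(=C)[C@H](C)/C=C(\C)C[C@H](C)CCCCCC/C=C\c1ccccc1
F0 | step 10 | none | none
F3 | step 11 | 2-[(3R,4E,7R,14Z)-2-chloro-3,5,7-trimethyl-15-phenylpentadeca-4,14-dien-2-yl]-4,4,5,5-tetramethyl-1,3,2-dioxaborolane (C2 epimers) | CC(Cl)(B1OC(C)(C)C(C)(C)O1)[C@H](C)/C=C(\C)C[C@H](C)CCCCCC/C=C\c2ccccc2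
F4 | step 11 | (3R,4E,7R,14Z)-3,5,7-trimethyl-15-phenylpentadeca-4,14-dien-2-one | CC(=O)[C@H](C)/C=C(\C)C[C@H](C)CCCCCC/C=C\c1ccccc1
F5 | step 11 | (3R,4E,7R,14Z)-2-hydroperoxy-3,5,7-trimethyl-15-phenylpentadeca-4,14-dien-2-ol (C2 epimers) | CC(O)(OO)[C@H](C)/C=C(\C)C[C@H](C)CCCCCC/C=C\c1ccccc1
F6 | step 11 | bromo[(3S,4S,5R,6S)-3-hydroxy-3,4,6-trimethyl-6-[(2R,9Z)-2-methyl-10-phenyldec-9-en-1-yl]-1,2-dioxan-5-yl]mercury | C[C@H](CCCCCC/C=C\c1ccccc1)C[C@@]1(C)[C@H]([Hg]Br)[C@@H](C)[C@@](C)(O)OO1
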